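The route cuts C8–C9, the sp–sp2 bond between the C7≡C8 triple bond on the 3-hydroxy-β ring and the C9=C10 trisubstituted alkene that opens the polyene. A Sonogashira coupling of an unprotected C11 ring alkyne (terminal C8–H) with an unprotected C29 (9E)-polyenyl iodide forms this bond with retention of alkene geometry and gives the C40 diol directly as the last step. The iodide comes from a Wittig union of an ε-ring C15 hydroxy-aldehyde, made from (R)-α-ionone by P450 monooxygenase hydroxylation at C3', with a C14 iodo-pentaenyl phosphonium salt built on a C10 dialdehyde. The alkyne comes from (4R,6R)-actinol.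

Key step: step 13

Remark: (R)-α-ionone of high enantiomeric purity, (4R,6R)-actinol and (2E,4E,6E)-2,7-dimethylocta-2,4,6-trienedial are taken as purchasable. Positions are given in carotenoid numbering (unprimed on the acetylenic half, primed on the ε half). All polyene steps are run under argon in the dark.

Step 1
Reactants: 1 (R)-α-ionone
Product: 2 (3R,6R)-3-hydroxy-α-ionone
Conditions: P450 BM3 variant (cytochrome P450 monooxygenase, trans-3-selective), NADP+ (cat.), glucose dehydrogenase, D-glucose, air, potassium phosphate buffer pH 7.5, 2% DMSO, 25 °C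
Reagents that add atoms: dioxygen, O=O
Why: Enzymatic allylic C–H hydroxylation (hydrogen abstraction and oxygen rebound), a known biotransformation of α-ionone; the active site should deliver oxygen to C3' on the face anti to the C6' side chain, setting 3'R (3',6'-trans) and leaving the side-chain enone untouched.

Step 2
Reactants: 2 (3R,6R)-3-hydroxy-α-ionone
Product: 3 (2E,4E)-5-[(1R,4R)-4-hydroxy-2,6,6-trimethylcyclohex-2-en-1-yl]-3-methylpenta-2,4-dienenitrile
Conditions: (EtO)2P(O)CH2CN (1.5 equiv), NaH (1.4 equiv), THF, 0 °C; then 2, 0 °C to rt; chromatography removes the 2Z isomer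
Reagents that add atoms: diethyl cyanomethylphosphonate, CCOP(=O)(CC#N)OCC
Why: Horner–Wadsworth–Emmons olefination of the methyl ketone with a stabilised anion too weakly basic to epimerise C6' or move the ring alkene; it tolerates the free hydroxyl and should favour the 9'E nitrile.

Step 3
Reactants: 3 the C15 hydroxy-nitrile
Product: 4 (2E,4E)-5-[(1R,4R)-4-hydroxy-2,6,6-trimethylcyclohex-2-en-1-yl]-3-methylpenta-2,4-dienal
Conditions: i-Bu2AlH (2.5 equiv), CH2Cl2, −78 to −40 °C; then aq. potassium sodium tartrate, wet SiO2, 0 °C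
Reagents that add atoms: water, O
Why: Half-reduction of the nitrile to the N-aluminoimine (one extra equivalent is consumed by the hydroxyl) and neutral hydrolysis to the enal, which avoids acid at the ring allylic alcohol and keeps both alkene geometries.

Step 4
Reactants: 5 but-2-yn-1-ol
Product: 7 (E)-3-iodobut-2-en-1-ol, via alkenylzirconocene 6 (not isolated)
Conditions: Cp2Zr(H)Cl (2.2 equiv), THF, 0 °C to rt; then I2, THF, 0 °C; aq. Na2S2O3
Reagents that add atoms: iodine, II
Why: Hydrozirconation–iodinolysis: after the first equivalent forms the zirconium alkoxide, syn addition of Zr–H places zirconium on C3 (methyl-bearing, distal to oxygen), and iodinolysis with retention should give the E iodide with iodine trans to CH2OH.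

Step 5
Reactants: 7 (E)-3-iodobut-2-en-1-ol
Product: 9 diethyl [(2E)-3-iodobut-2-en-1-yl]phosphonate, via allylic bromide 8 (not isolated)
Conditions: CBr4, PPh3, CH2Cl2, 0 °C; evaporate; then P(OEt)3, 90 °C
Reagents that add atoms: triethyl phosphite, CCOP(OCC)OCC; carbon tetrabromide, BrC(Br)(Br)Br (bromine of intermediate 8 only)
Why: Appel bromination under neutral conditions followed by Michaelis–Arbuzov reaction of the crude primary allylic bromide; the vinyl iodide is inert to both and keeps its geometry.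

Step 6
Reactants: 9 diethyl [(2E)-3-iodobut-2-en-1-yl]phosphonate; 10 (2E,4E,6E)-2,7-dimethylocta-2,4,6-trienedial (C10 dialdehyde)
Product: 12 (2E,4E,6E,8E,10E)-11-iodo-2,7-dimethyldodeca-2,4,6,8,10-pentaenal, via phosphonate sodium salt 11 (not isolated)
Conditions: NaN(SiMe3)2, THF, −78 °C; then cannulate into 10 (3 equiv), THF, −78 to 0 °C
Reagents that add atoms: none
Why: Horner–Wadsworth–Emmons olefination of an allylic phosphonate anion, which should be E-selective at the new C11=C12 bond; inverse addition to excess symmetrical dialdehyde favours mono-olefination and unreacted 10 is recovered.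

Step 7
Reactants: 12 the C14 iodo-pentaenal
Product: 13 (2E,4E,6E,8E,10E)-11-iodo-2,7-dimethyldodeca-2,4,6,8,10-pentaen-1-ol
Conditions: NaBH4, MeOH/CH2Cl2, 0 °C
Reagents that add atoms: none
Why: Chemoselective 1,2-reduction of the conjugated aldehyde by borohydride leaves the polyene and the vinyl iodide intact.

Step 8
Reactants: 13 the C14 iodo-pentaenol
Product: 14 [(2E,4E,6E,8E,10E)-11-iodo-2,7-dimethyldodeca-2,4,6,8,10-pentaen-1-yl]triphenylphosphonium bromide
Conditions: PPh3·HBr, MeOH, rt
Reagents that add atoms: triphenylphosphine hydrobromide, [Br-].c1ccccc1[PH+](c1ccccc1)c1ccccc1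
Why: Classical conversion of a polyenylic alcohol into its Wittig salt: acid-promoted ionisation to a delocalised polyenyl cation and capture by PPh3 at the unhindered primary terminus C12', which restores full conjugation.

Step 9
Reactants: 14 the C14 phosphonium bromide; 4 the C15 hydroxy-aldehyde
Product: 15 (1R,4R)-4-[(1E,3E,5E,7E,9E,11E,13E,15E)-16-iodo-3,7,12-trimethylheptadeca-1,3,5,7,9,11,13,15-octaen-1-yl]-3,5,5-trimethylcyclohex-2-en-1-ol (C29 iodide)
Conditions: NaOMe, MeOH/CH2Cl2, 0 °C to rt; then EtOAc, 60 °C (equilibration of 11'Z to 11'E)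
Reagents that add atoms: none
Why: Wittig olefination of the alkoxide-generated conjugated ylide with the enal tolerates the free hydroxyl and forms C11'=C12'; the hindered 11'Z isomer (C10'–H against the C13' methyl) should isomerise thermally to the all-E iodide.

Step 10
Reactants: 16 (4R,6R)-4-hydroxy-2,2,6-trimethylcyclohexan-1-one (actinol)
Product: 17 (4R,6R)-4-[(tert-butyldimethylsilyl)oxy]-2,2,6-trimethylcyclohexan-1-one
Conditions: TBSCl, imidazole, DMF, rt
Reagents that add atoms: tert-butyldimethylsilyl chloride, CC(C)(C)[Si](C)(C)Cl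
Why: Silyl ether formation at the unhindered secondary alcohol masks the hydroxyl for the enolate step.

Step 11
Reactants: 17 the silylated actinol
Product: 19 (4R)-4-[(tert-butyldimethylsilyl)oxy]-2,6,6-trimethylcyclohex-1-en-1-yl trifluoromethanesulfonate, via lithium enolate 18 (not isolated)
Conditions: LiN(i-Pr)2, THF, −78 to 0 °C; then PhNTf2, −78 °C to rt
Reagents that add atoms: N-phenylbis(trifluoromethanesulfonimide), O=S(=O)(N(c1ccccc1)S(=O)(=O)C(F)(F)F)C(F)(F)F
Why: Deprotonation can occur only at C6 (the other α-carbon is quaternary), giving a single tetrasubstituted enolate that is O-triflated; the C6 stereocentre is erased on purpose and C4 is untouched.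

Step 12
Reactants: 19 the enol triflate
Product: 21 (1R)-4-ethynyl-3,5,5-trimethylcyclohex-3-en-1-ol, via silylated enyne 20 (not isolated)
Conditions: PdCl2(PPh3)2 (5 mol%), CuI (10 mol%), Me3SiC≡CH, Et3N, DMF, 50 °C; then TBAF (3 equiv), THF, rt
Reagents that add atoms: ethynyltrimethylsilane, C#C[Si](C)(C)C
Why: Sonogashira coupling of the hindered enol triflate with trimethylsilylacetylene, then fluoride cleavage of the C–SiMe3 and O–Si bonds in the same flask, gives the free hydroxy alkyne with the (R) carbinol centre unchanged.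

Step 13
Reactants: 15 the C29 iodide; 21 (1R)-4-ethynyl-3,5,5-trimethylcyclohex-3-en-1-ol
Product: 22 (3R,3'R,6'R)-7,8-didehydro-β,ε-carotene-3,3'-diol (all-E; CNP0232536.1)
Conditions: Pd(PPh3)4 (10 mol%), CuI (20 mol%), i-Pr2NH, THF (degassed), rt, dark
Reagents that add atoms: none
Why: Sonogashira alkynyl–alkenyl coupling: zerovalent palladium inserts into the C9–I bond of 15, the copper acetylide formed from the terminal C8–H of 21 transmetalates, and reductive elimination forms the C8–C9 sp–sp2 bond. The closest known reaction type is the palladium/copper coupling of terminal alkynes with simple (E)-2-iodoalkenes, here applied to a polyenyl iodide. No ring is closed and no stereocentre is created; the C9=C10 E geometry is inherited from the iodide because oxidative addition and reductive elimination are stereoretentive. The step needs chemoselectivity for the C–I bond over eight conjugated alkenes and two free hydroxyls, which the weak C(sp2)–I bond secures at room temperature, and suppression of oxidative alkyne dimerisation, which exclusion of oxygen secures. Mild, dark conditions should leave the C3, C3' and C6' stereocentres and the isomerisation-prone 9E enyne untouched, and no deprotection follows.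

Compound list
1 | (R)-α-ionone, (3E)-4-[(1R)-2,6,6-trimethylcyclohex-2-en-1-yl]but-3-en-2-one | CC1=CCCC(C)(C)[C@H]1/C=C/C(C)=O | starting material
2 | (3R,6R)-3-hydroxy-α-ionone, (3E)-4-[(1R,4R)-4-hydroxy-2,6,6-trimethylcyclohex-2-en-1-yl]but-3-en-2-one | CC1=C[C@H](O)CC(C)(C)[C@H]1/C=C/C(C)=O | intermediate
3 | (2E,4E)-5-[(1R,4R)-4-hydroxy-2,6,6-trimethylcyclohex-2-en-1-yl]-3-methylpenta-2,4-dienenitrile | CC1=C[C@H](O)CC(C)(C)[C@H]1/C=C/C(C)=C/C#N | intermediate
4 | (2E,4E)-5-[(1R,4R)-4-hydroxy-2,6,6-trimethylcyclohex-2-en-1-yl]-3-methylpenta-2,4-dienal | CC1=C[C@H](O)CC(C)(C)[C@H]1/C=C/C(C)=C/C=O | intermediate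
5 | but-2-yn-1-ol | CC#CCO | starting material
6 | (E)-alkenylzirconocene of but-2-yn-1-ol (C3–Zr and O–Zr, each Cp2ZrCl) | C/C([Zr](Cl)(C1C=CC=C1)C1C=CC=C1)=C\CO[Zr](Cl)(C1C=CC=C1)C1C=CC=C1 | intermediate
7 | (E)-3-iodobut-2-en-1-ol | C/C(I)=C\CO | intermediate
8 | (E)-1-bromo-3-iodobut-2-ene | C/C(I)=C\CBr | intermediate
9 | diethyl [(2E)-3-iodobut-2-en-1-yl]phosphonate | CCOP(=O)(OCC)C/C=C(\C)I | intermediate
10 | (2E,4E,6E)-2,7-dimethylocta-2,4,6-trienedial | O=C/C(C)=C/C=C/C=C(C)/C=O | starting material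
11 | sodium salt of phosphonate 9 (carbanion at C1) | [Na+].CCOP(=O)(OCC)[CH-]/C=C(\C)I | intermediate
12 | (2E,4E,6E,8E,10E)-11-iodo-2,7-dimethyldodeca-2,4,6,8,10-pentaenal | O=C/C(C)=C/C=C/C=C(C)/C=C/C=C(\C)I | intermediate
13 | (2E,4E,6E,8E,10E)-11-iodo-2,7-dimethyldodeca-2,4,6,8,10-pentaen-1-ol | OC/C(C)=C/C=C/C=C(C)/C=C/C=C(\C)I | intermediate
14 | [(2E,4E,6E,8E,10E)-11-iodo-2,7-dimethyldodeca-2,4,6,8,10-pentaen-1-yl]triphenylphosphonium bromide | [Br-].c1ccccc1[P+](c1ccccc1)(c1ccccc1)C/C(C)=C/C=C/C=C(C)/C=C/C=C(\C)I | intermediate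
15 | (1R,4R)-4-[(1E,3E,5E,7E,9E,11E,13E,15E)-16-iodo-3,7,12-trimethylheptadeca-1,3,5,7,9,11,13,15-octaen-1-yl]-3,5,5-trimethylcyclohex-2-en-1-ol | CC1=C[C@H](O)CC(C)(C)[C@H]1/C=C/C(C)=C/C=C/C(C)=C/C=C/C=C(C)/C=C/C=C(\C)I | intermediate
16 | (4R,6R)-4-hydroxy-2,2,6-trimethylcyclohexan-1-one (actinol) | O=C1C(C)(C)C[C@H](O)C[C@H]1C | starting material
17 | (4R,6R)-4-[(tert-butyldimethylsilyl)oxy]-2,2,6-trimethylcyclohexan-1-one | O=C1C(C)(C)C[C@H](O[Si](C)(C)C(C)(C)C)C[C@H]1C | intermediate
18 | lithium (4R)-4-[(tert-butyldimethylsilyl)oxy]-2,6,6-trimethylcyclohex-1-en-1-olate | [Li+].[O-]C1=C(C)C[C@@H](O[Si](C)(C)C(C)(C)C)CC1(C)C | intermediate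
19 | (4R)-4-[(tert-butyldimethylsilyl)oxy]-2,6,6-trimethylcyclohex-1-en-1-yl trifluoromethanesulfonate | O=S(=O)(OC1=C(C)C[C@@H](O[Si](C)(C)C(C)(C)C)CC1(C)C)C(F)(F)F | intermediate
20 | tert-butyldimethyl{[(1R)-3,5,5-trimethyl-4-[(trimethylsilyl)ethynyl]cyclohex-3-en-1-yl]oxy}silane | C[Si](C)(C)C#CC1=C(C)C[C@@H](O[Si](C)(C)C(C)(C)C)CC1(C)C | intermediate
21 | (1R)-4-ethynyl-3,5,5-trimethylcyclohex-3-en-1-ol | C#CC1=C(C)C[C@@H](O)CC1(C)C | intermediate
22 | (3R,3'R,6'R)-7,8-didehydro-β,ε-carotene-3,3'-diol, all-E (CNP0232536.1) | CC1=C[C@H](O)CC(C)(C)[C@H]1/C=C/C(C)=C/C=C/C(C)=C/C=C/C=C(C)/C=C/C=C(\C)C#CC1=C(C)C[C@@H](O)CC1(C)C | target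

Total step count: 13. Longest linear sequence: 7 steps (steps 4, 5, 6, 7, 8, 9 and 13).

Steps most likely to fail

Step 13. The coupling may be defeated by oxidative dimerisation of the alkyne, by slow turnover with decay of the polyenyl iodide under amine and copper, or by 9E/9Z isomerisation of the product. The fallback changes the nucleophile to a tin acetylide and removes copper and amine. It sets out from 21 and comes back at 22. Alkyne 21 is treated with n-BuLi (2.1 equiv) and then Bu3SnCl, and aqueous work-up frees the hydroxyl to give (1R)-3,5,5-trimethyl-4-[(tributylstannyl)ethynyl]cyclohex-3-en-1-ol F1. A Stille coupling of F1 with 15 (Pd2(dba)3, AsPh3, NMP, rt) forms the same C8–C9 bond and gives 22 directly.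

Step 1. The enzymatic hydroxylation may show insufficient regio- or facial selectivity, over-oxidation to the 3'-ketone, or poor conversion at preparative substrate loading.

Step 9. The Wittig union may give an E/Z mixture at C11'=C12' that does not equilibrate cleanly, and the iodo-polyene may decay on heating. The fallback replaces the ylide with an E-selective phosphonate carbanion on protected material. It sets out from 13 and 4 and comes back at 15.
- Appel bromination of 13 (CBr4, PPh3, CH2Cl2, 0 °C) gives (2E,4E,6E,8E,10E)-1-bromo-11-iodo-2,7-dimethyldodeca-2,4,6,8,10-pentaene F2.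
- Arbuzov reaction (P(OEt)3, 80 °C) gives diethyl [(2E,4E,6E,8E,10E)-11-iodo-2,7-dimethyldodeca-2,4,6,8,10-pentaen-1-yl]phosphonate F3.
- Silylation of 4 (TBSCl, imidazole, DMF) gives (2E,4E)-5-[(1R,4R)-4-(tert-butyldimethylsilyloxy)-2,6,6-trimethylcyclohex-2-en-1-yl]-3-methylpenta-2,4-dienal F4.
- Horner–Wadsworth–Emmons reaction of F3 (NaN(SiMe3)2, THF, −78 °C) with F4 gives the silyl ether of the C29 iodide, tert-butyl{[(1R,4R)-4-[(1E,3E,5E,7E,9E,11E,13E,15E)-16-iodo-3,7,12-trimethylheptadeca-1,3,5,7,9,11,13,15-octaen-1-yl]-3,5,5-trimethylcyclohex-2-en-1-yl]oxy}dimethylsilane F5.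
- TBAF (THF, 0 °C) returns 15.

Further compounds
F1 | step 13 | (1R)-3,5,5-trimethyl-4-[(tributylstannyl)ethynyl]cyclohex-3-en-1-ol | CCCC[Sn](CCCC)(CCCC)C#CC1=C(C)C[C@@H](O)CC1(C)C
F2 | step 9 | (2E,4E,6E,8E,10E)-1-bromo-11-iodo-2,7-dimethyldodeca-2,4,6,8,10-pentaene | BrC/C(C)=C/C=C/C=C(C)/C=C/C=C(\C)I
F3 | step 9 | diethyl [(2E,4E,6E,8E,10E)-11-iodo-2,7-dimethyldodeca-2,4,6,8,10-pentaen-1-yl]phosphonate | CCOP(=O)(OCC)C/C(C)=C/C=C/C=C(C)/C=C/C=C(\C)I
F4 | step 9 | (2E,4E)-5-[(1R,4R)-4-(tert-butyldimethylsilyloxy)-2,6,6-trimethylcyclohex-2-en-1-yl]-3-methylpenta-2,4-dienal | CC1=C[C@H](O[Si](C)(C)C(C)(C)C)CC(C)(C)[C@H]1/C=C/C(C)=C/C=O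
F5 | step 9 | tert-butyl{[(1R,4R)-4-[(1E,3E,5E,7E,9E,11E,13E,15E)-16-iodo-3,7,12-trimethylheptadeca-1,3,5,7,9,11,13,15-octaen-1-yl]-3,5,5-trimethylcyclohex-2-en-1-yl]oxy}dimethylsilane | CC1=C[C@H](O[Si](C)(C)C(C)(C)C)CC(C)(C)[C@H]1/C=C/C(C)=C/C=C/C(C)=C/C=C/C=C(C)/C=C/C=C(\C)I
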